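Atoms carry lignan locants throughout: C7/C7' are the benzylic ring carbons, C8 is the ring-fusion carbinol, C8' the ring-fusion CH, and C9/C9' the OCH2 carbons on C8/C8'. Ring A is O–C7'–C8'–C8–C9 and ring B is O–C7–C8–C8'–C9'. Compounds are numbered 1–20 in the order of the steps. "Aryl" in shortened names means 4-(tert-butyldimethylsilyloxy)-3-methoxyphenyl, and "menthyl" means (1R,2S,5R)-2-isopropyl-5-methylcyclohexyl.

## Analysis of the target

8-Hydroxypinoresinol (20) is a furofuran lignan: rings A and B are two tetrahydrofurans that share the C8–C8' bond in a cis-fused 3,7-dioxabicyclo[3.3.0]octane, with a 4-hydroxy-3-methoxyphenyl group on each of C7 and C7' and a tertiary hydroxyl on C8. The four contiguous stereocentres are (7R,8S,7'S,8'R). The cis fusion places the C8 hydroxyl and the C8' hydrogen on the convex face, and both aryl groups are exo, the C7 aryl cis to the C8 hydroxyl and the C7' aryl cis to H-8'. The sensitive groups are the two phenols (oxidation, quinone methide formation), the two benzylic ether bonds C7–O and C7'–O (ionised by acid, cleaved by hydrogenolysis, so benzyl protection is excluded) and the tertiary alcohol, which sits next to benzylic C7 and invites a pinacol-type shift whenever C7 becomes cationic. The difficulty compared with pinoresinol is the lost symmetry: C8 is fully substituted and oxygenated, so the two halves cannot come from a dimerisation, and C8 and C8' must be fixed relative to each other (otherwise the bicycle cannot close) and absolutely. The strategy rests on the chain C9–C8–C8'–C9' with oxygen on C8. It has the carbon and oxidation pattern of a 5-alkoxy-2(5H)-furanone, with C9 as lactone carbonyl, C8 as α-carbon, C8' as electrophilic β-carbon and C9' as acetal carbon. C7' can therefore be delivered to C8' as a carbanion, and oxygen and then C7 can be delivered to C8 as electrophiles.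

## Retrosynthetic reasoning

**Protecting groups (20 from 19).** The last step only removes silicon. Target 20 is traced to its tris-silyl derivative 19, with aryl tert-butyldimethylsilyl ethers and a triethylsilyl ether on the C8 oxygen. All three fall to fluoride under buffered conditions that leave the benzylic ethers alone.

**Both benzylic C–O bonds (19 from 17).** The C7'–O bond of ring A and the C7–O bond of ring B are cut together, leading to the open tetraol 17. These bonds are chosen because each benzylic carbon carries an electron-rich arene and ionises easily, while the primary hydroxyls on C9 and C9' sit at the right distance for five-membered closure. The gain is that C7 and C7' need no control before this point: they are created in the ring closure itself, where the exo position of each aryl group is favoured and ionisation is reversible. Only C8 and C8' must be correct in 17.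

**Oxidation levels (17 from 16 from 15).** The two primary alcohols of 17 are traced to a lactone carbonyl (C9) and a menthyl acetal carbon (C9'), and the C7' carbinol to an aryl ketone, so that one hydride reduction of keto lactone 16 delivers 17 and releases the auxiliary. The ketone in 16 is the unmasked form of the dithiane in 15.

**C7–C8 bond (15 from 13 and 7).** Cutting C7–C8 gives the enolate of the α-silyloxy lactone 13 and aldehyde 7. This carbon–carbon bond is placed after the carbon–oxygen bond at C8 on purpose. The last substituent to arrive at C8 enters anti to the bulky C8' substituent, and the bicycle needs C7 trans to the C7'-bearing group on the lactone (C8 oxygen cis to it). Introducing oxygen last would give the diastereomer that cannot close to a cis-fused furofuran. Lactone 13 is the silyl ether of hydroxy lactone 12.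

**C7'–C8' and C8–O bonds (12 from 9 and 5).** Both bonds are cut in one operation. Conjugate addition of the lithiated dithiane 10 (from 9) to butenolide 5 forms C7'–C8', and the resulting enolate 11 is oxidised at C8 by an electrophilic oxygen-transfer reagent. The cut is made here because it separates the molecule into the four-carbon lactone and one aryl unit, fixes C8' from a cheap auxiliary, and puts oxygen on C8 without a separate enolisation.

**Precursors (5 from 2 and 3, 2 from 1; 9 from 7 and 8, 7 from 6).** Butenolide 5 comes from furfural 1 by photo-oxygenation to 2 and acetalisation with (−)-menthol 3, the (5R)-epimer being secured by crystallisation. Dithiane 9 comes from vanillin 6 through silyl ether 7 and propane-1,3-dithiol 8. Aldehyde 7 serves twice, as the source of 9 and as the aldol partner.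

## Alternatives that were turned down

**Alternative 1: twofold C-arylation of a preformed bicycle.**
- Disconnection: both aryl–carbon bonds at C7 and C7', leaving a core that already holds rings A and B, C8 and C8'.
- Forward key step: a Lewis acid ionises the two anomeric acetates of 2,6-diacetoxy-1-(triethylsilyloxy)-3,7-dioxabicyclo[3.3.0]octane A2, and [4-(tert-butyldimethylsilyloxy)-3-methoxyphenyl]zinc bromide A3 adds to each oxocarbenium ion from the convex face. The product A1 is the same compound as 19.
- For it: both aryl groups arrive in one late step, and C7 and C7' are set kinetically and irreversibly by the shape of the bicycle.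
- Against it: all the difficulty moves into A2. From (S)-malic acid A4, whose carbinol carbon would become C8, two formyl-level carbons must be attached to adjacent carbons with control, one of them making the oxygenated quaternary centre. The risk therefore lies well before the key step. The cation at C7 is inductively retarded by the neighbouring silyloxy carbon, the cation at C7' can lose H-8' to give an enol ether, and a mono-arylated intermediate holds an acid-labile benzylic ether.
- Comparison: on control of C7 and C7' this alternative is stronger than the chosen route, which relies on reversible cation closure. The chosen route offers instead key-step precursors 5 and 9 in two steps each and a quaternary C8 made by ordinary enolate chemistry.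

**Alternative 2: Prins–pinacol construction of ring A.**
- Disconnection: C7'–O, C7'–C8' and C8–C9 of ring A.
- Forward key step: 4-formyl-2-methoxyphenyl pivalate A6 and the allylic diol A7 form a dioxolane acetal in the flask. A tin Lewis acid opens it to an oxocarbenium ion, the alkene attacks (C7'–C8'), and C9 shifts to the resulting cation at C8 with ring contraction. The product is the ring A aldehyde A5, carrying a formyl group and an arylmethyl group on C8.
- For it: three bonds, ring A and the quaternary centre form in one chair-organised event, so C7', C8' and C8 are related kinetically.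
- Against it: both C8 substituents arrive at the wrong oxidation level. The C8 oxygen is only latent in the formyl group and needs a peracid-type excision on a neopentyl aldehyde beside electron-rich arenes. C7 arrives as CH2, so ring B needs a benzylic oxidation in a molecule that already has a second oxidisable benzylic ether. The single stereocentre of A7 is destroyed in the shift and must itself be made enantioselectively (its configuration is drawn for a chair with the metal alkoxide equatorial, which is not assured). Three different protecting groups are also needed.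
- Comparison: this alternative is stronger on fixing C7' relative to C8' and C8. The chosen route offers the correct oxidation level at C8 and C7 directly and a shorter path after the key step.

**Alternative 3: ketene [2+2] cycloaddition and ring expansion.**
- Disconnection: C7–C8 and C8'–C9', with the ring B oxygen inserted afterwards.
- Forward key step: the aryl ketene A11, formed from the arylacetyl chloride A10 and a tertiary amine, adds across the C8=C8' bond of the ring A silyl enol ether A9. The product is the cyclobutanone A8, a 4,7-diaryl-1-silyloxy-3-oxabicyclo[3.2.0]heptan-6-one. Peracid ring expansion with migration of benzylic C7 and reduction of the lactone would follow.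
- For it: the oxygenated quaternary C8, the C7–C8 bond and a necessarily cis ring fusion come in one step, with regiochemistry fixed by the enol ether polarity. On the ring fusion it is at least as secure as the chosen route.
- Against it: ketene cycloadditions place the larger ketene substituent on the concave face, the opposite of the exo aryl drawn in A8. Correcting C7 by enolisation exposes a β-silyloxy cyclobutanone that opens readily by retro-aldol. Enantiopure A9 needs its own asymmetric synthesis of C7' and a regiodefined enol ether (C8=C8' and not C8=C9). The lactone must still be taken down to the ether.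
- Comparison: the chosen route avoids strained intermediates and takes its absolute configuration from a crystalline auxiliary.

Key step: step 5

Remark on the chemistry: the carbinol centres C7 (in 15, 16, 17, 18) and C7' (in 17) are expected as epimer mixtures and are written without configuration; both are re-formed in step 10.

## Route

Step 1
Reactants: 1 furfural
Product: 2 5-hydroxy-2(5H)-furanone (racemic)
Conditions: O2, rose bengal (C20H2Cl4I4Na2O5, cat.), MeOH, hν (visible), rt
Reagents that add atoms: oxygen, O=O
Why: Dye-sensitised singlet-oxygen [4+2] cycloaddition across C2/C5 of the furan gives an endoperoxide; methanol adds to the formyl group and the adduct fragments with loss of methyl formate, leaving the hydroxybutenolide (photo-oxygenation of furfural).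

Step 2
Reactants: 2 5-hydroxy-2(5H)-furanone; 3 (−)-menthol
Product: 5 (5R)-5-[(1R,2S,5R)-menthyloxy]-2(5H)-furanone, via (5S)-5-(menthyloxy)-2(5H)-furanone 4 (not isolated)
Conditions: camphor-10-sulfonic acid (cat.), toluene, reflux (Dean–Stark); crystallise from petroleum ether; mother liquor re-equilibrated with the same acid and recrystallised
Reagents that add atoms: none
Why: Acid-catalysed acetalisation of the pseudo-acid hydroxyl through the furanone oxocarbenium ion gives both acetal epimers; the (5R)-epimer 5 crystallises while the (5S)-epimer 4 re-ionises under the acid, so the material is funnelled into 5 (crystallisation-driven epimer convergence). This acetal carbon is the stereocentre that later controls C8'.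

Step 3
Reactants: 6 vanillin
Product: 7 4-(tert-butyldimethylsilyloxy)-3-methoxybenzaldehyde
Conditions: TBSCl, imidazole, DMF, rt
Reagents that add atoms: tert-butyldimethylsilyl chloride, CC(C)(C)[Si](C)(C)Cl
Why: Standard phenol silylation; the aryl silyl ether tolerates organolithium bases and cold hydride and is removed by fluoride at the end without touching the benzylic ethers.

Step 4
Reactants: 7 4-(tert-butyldimethylsilyloxy)-3-methoxybenzaldehyde; 8 propane-1,3-dithiol
Product: 9 2-[4-(tert-butyldimethylsilyloxy)-3-methoxyphenyl]-1,3-dithiane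
Conditions: BF3·OEt2 (0.2 equiv), CH2Cl2, 0 °C
Reagents that add atoms: none
Why: Lewis-acid-catalysed dithioacetalisation of the aromatic aldehyde; catalytic acid at 0 °C spares the aryl silyl ether.

Step 5
Reactants: 9 2-[4-(tert-butyldimethylsilyloxy)-3-methoxyphenyl]-1,3-dithiane; 5 (5R)-5-[(1R,2S,5R)-menthyloxy]-2(5H)-furanone
Product: 12 (3R,4R,5R)-4-{2-[4-(tert-butyldimethylsilyloxy)-3-methoxyphenyl]-1,3-dithian-2-yl}-3-hydroxy-5-[(1R,2S,5R)-menthyloxy]dihydrofuran-2(3H)-one (3,4-trans-4,5-trans), via 2-lithio-2-aryl-1,3-dithiane 10 (not isolated), via lithium lactone enolate 11 (not isolated)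
Conditions: n-BuLi, THF, −78 → −30 °C; 5, −78 °C; then 2-(phenylsulfonyl)-3-phenyloxaziridine, −78 °C; sat. aq. NH4Cl, −78 °C
Reagents that add atoms: 2-(phenylsulfonyl)-3-phenyloxaziridine, O=S(=O)(c1ccccc1)N1OC1c1ccccc1
Why: Deprotonation of 9 gives the sulfur-stabilised benzylic carbanion 10, an acyl-anion equivalent for C7', which adds in Michael fashion to the β-carbon of 5 and forms the C7'–C8' bond and the lithium enolate 11. The closest known reaction type is the tandem conjugate addition–enolate trapping of 5-alkoxy-2(5H)-furanones with lithiated 2-aryl-1,3-dithianes, joined here to the Davis-type hydroxylation of ester enolates by N-sulfonyloxaziridines. The step closes no ring. C8' is controlled by the (5R) acetal centre: the menthyloxy group covers one face of the flat butenolide, so the bulky nucleophile enters trans to it. The enolate carbon C8 then attacks the oxaziridine oxygen with expulsion of the sulfonylimine, from the face away from the new dithianyl substituent, which gives the 3,4-trans lactone. This C8 configuration is erased by enolisation in step 7, so only the C8' outcome is carried into the target. The step needs 1,4- over 1,2-regioselectivity, which the soft delocalised dithianyl anion and the unhindered β-carbon provide. It also needs chemoselectivity for the enolate carbon over the dithiane sulfur and over addition to the released imine, which the anionic enolate, the low temperature and a cold quench should secure.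

Step 6
Reactants: 12 hydroxy lactone
Product: 13 (3R,4R,5R)-4-{2-[4-(tert-butyldimethylsilyloxy)-3-methoxyphenyl]-1,3-dithian-2-yl}-5-[(1R,2S,5R)-menthyloxy]-3-(triethylsilyloxy)dihydrofuran-2(3H)-one
Conditions: Et3SiOSO2CF3, 2,6-lutidine, CH2Cl2, −78 → 0 °C
Reagents that add atoms: triethylsilyl trifluoromethanesulfonate, CC[Si](CC)(CC)OS(=O)(=O)C(F)(F)F
Why: Silyl triflate silylation of the hindered secondary alcohol; the triethylsilyl ether tolerates the amide base of step 7, blocks alkoxide-driven fragmentation at C8 in steps 8 and 9, and still falls to fluoride in step 11.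

Step 7
Reactants: 13 silyloxy lactone; 7 4-(tert-butyldimethylsilyloxy)-3-methoxybenzaldehyde
Product: 15 (3R,4R,5R)-3-{[4-(tert-butyldimethylsilyloxy)-3-methoxyphenyl](hydroxy)methyl}-4-{2-[4-(tert-butyldimethylsilyloxy)-3-methoxyphenyl]-1,3-dithian-2-yl}-5-[(1R,2S,5R)-menthyloxy]-3-(triethylsilyloxy)dihydrofuran-2(3H)-one (C7 carbinol epimers), via α-silyloxy lactone lithium enolate 14 (not isolated)
Conditions: LiN(iPr)2, THF, −78 °C; 7, −78 °C; AcOH, −78 °C
Reagents that add atoms: none
Why: The amide base removes the C8 hydrogen of 13 to give the tetrasubstituted enolate 14, which has no β-leaving group on C8' and should persist at −78 °C. Lithium aldol addition to the non-enolisable aldehyde 7 takes place on the face opposite the dithianyl substituent on C8', making C8 quaternary with its oxygen cis to the C7'-bearing group, the only arrangement that can later close to a cis-fused bicycle. The new carbinol centre C7 is not controlled and need not be.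

Step 8
Reactants: 15 aldol adduct
Product: 16 (3R,4R,5R)-4-[4-(tert-butyldimethylsilyloxy)-3-methoxybenzoyl]-3-{[4-(tert-butyldimethylsilyloxy)-3-methoxyphenyl](hydroxy)methyl}-5-[(1R,2S,5R)-menthyloxy]-3-(triethylsilyloxy)dihydrofuran-2(3H)-one (C7 epimers)
Conditions: Hg(ClO4)2·3H2O, CaCO3, THF/H2O (5:1), 0 °C → rt
Reagents that add atoms: water, O
Why: Thiophilic divalent mercury opens the thioketal through the aryl-stabilised thionium ion, which water captures (dithiane hydrolysis); CaCO3 keeps the medium near neutral so that the silyl ethers, the acetal, the aldol unit and the now enolisable C8'–H are left alone. The C7 and C7' side chains are trans on the lactone, which rules out an internal hemiketal.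

Step 9
Reactants: 16 keto lactone
Product: 17 (2S,3R)-1,4-bis[4-(tert-butyldimethylsilyloxy)-3-methoxyphenyl]-2,3-bis(hydroxymethyl)-2-(triethylsilyloxy)butane-1,4-diol (C7 and C7' epimers; 8S,8'R in lignan locants)
Conditions: LiAlH4, THF, −78 → 0 °C; then H2O, 15% aq. NaOH, H2O
Reagents that add atoms: none
Why: Hydride reduces the aryl ketone to the C7' carbinol and the lactone to the C9 alcohol; opening of the lactone exposes C9' as a menthyl hemiacetal alkoxide, which collapses to the aldehyde and is reduced to the C9' alcohol with release of menthol. Carbonyl reduction is faster than enolisation at C8', and the aryl and tertiary silyl ethers are not attacked by cold hydride, so C8 and C8' pass unchanged.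

Step 10
Reactants: 17 tetraol
Product: 19 (7R,8S,7'S,8'R)-8-O-triethylsilyl-8-hydroxypinoresinol bis(tert-butyldimethylsilyl) ether, via monocyclic ring A tetrahydrofuran 18 (not isolated)
Conditions: camphor-10-sulfonic acid (0.2 equiv), 4 Å molecular sieves, CH2Cl2, 0 °C → rt
Reagents that add atoms: none
Why: Acid-catalysed SN1 etherification: each electron-rich benzylic alcohol ionises to a quinoid benzylic cation that is captured 5-exo by the primary hydroxyl (C9–OH onto C7', then C9'–OH onto C7); the C7' cation, not flanked by the oxygenated quaternary carbon, should form first, hence 18. Both benzylic centres are created here: in 18 the aryl group settles trans to the C8' hydroxymethyl group, and in the second closure only a cis fusion is possible and the aryl group takes the convex face, next to the small C8 oxygen and away from C9. Reversible ionisation lets the exo,exo isomer accumulate.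

Step 11
Reactants: 19 tris-silyl ether
Product: 20 8-hydroxypinoresinol
Conditions: Bu4NF, AcOH, THF, 0 °C → rt
Reagents that add atoms: none
Why: Fluoride cleaves the two aryl silyl ethers and the tertiary triethylsilyl ether (desilylation); acetic acid buffers the phenoxides so that no quinone methide opens the benzylic ethers. No stereocentre is touched.

## Compound list

1 | furfural (furan-2-carbaldehyde) | O=Cc1ccco1 | starting material
2 | 5-hydroxy-2(5H)-furanone (racemic) | O=C1C=CC(O)O1 | intermediate
3 | (−)-menthol, (1R,2S,5R)-2-isopropyl-5-methylcyclohexan-1-ol | O[C@@H]1C[C@H](C)CC[C@H]1C(C)C | starting material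
4 | (5S)-5-[(1R,2S,5R)-menthyloxy]-2(5H)-furanone (not isolated, equilibrated to 5) | O=C1C=C[C@@H](O[C@@H]2C[C@H](C)CC[C@H]2C(C)C)O1 | intermediate
5 | (5R)-5-[(1R,2S,5R)-menthyloxy]-2(5H)-furanone | O=C1C=C[C@H](O[C@@H]2C[C@H](C)CC[C@H]2C(C)C)O1 | intermediate
6 | vanillin (4-hydroxy-3-methoxybenzaldehyde) | COc1cc(C=O)ccc1O | starting material
7 | 4-(tert-butyldimethylsilyloxy)-3-methoxybenzaldehyde | COc1cc(C=O)ccc1O[Si](C)(C)C(C)(C)C | intermediate
8 | propane-1,3-dithiol | SCCCS | starting material
9 | 2-[4-(tert-butyldimethylsilyloxy)-3-methoxyphenyl]-1,3-dithiane | COc1cc(C2SCCCS2)ccc1O[Si](C)(C)C(C)(C)C | intermediate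
10 | 2-lithio-2-[4-(tert-butyldimethylsilyloxy)-3-methoxyphenyl]-1,3-dithiane (not isolated) | [Li]C1(c2ccc(O[Si](C)(C)C(C)(C)C)c(OC)c2)SCCCS1 | intermediate
11 | lithium enolate of (4R,5R)-4-(2-aryl-1,3-dithian-2-yl)-5-(menthyloxy)dihydrofuran-2(3H)-one (not isolated) | [Li]OC1=C[C@@H](C2(c3ccc(O[Si](C)(C)C(C)(C)C)c(OC)c3)SCCCS2)[C@H](O[C@@H]4C[C@H](C)CC[C@H]4C(C)C)O1 | intermediate
12 | (3R,4R,5R)-4-{2-[4-(tert-butyldimethylsilyloxy)-3-methoxyphenyl]-1,3-dithian-2-yl}-3-hydroxy-5-[(1R,2S,5R)-menthyloxy]dihydrofuran-2(3H)-one | O=C1O[C@@H](O[C@@H]2C[C@H](C)CC[C@H]2C(C)C)[C@H](C4(c3ccc(O[Si](C)(C)C(C)(C)C)c(OC)c3)SCCCS4)[C@H]1O | intermediate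
13 | (3R,4R,5R)-4-{2-[4-(tert-butyldimethylsilyloxy)-3-methoxyphenyl]-1,3-dithian-2-yl}-5-[(1R,2S,5R)-menthyloxy]-3-(triethylsilyloxy)dihydrofuran-2(3H)-one | O=C1O[C@@H](O[C@@H]2C[C@H](C)CC[C@H]2C(C)C)[C@H](C4(c3ccc(O[Si](C)(C)C(C)(C)C)c(OC)c3)SCCCS4)[C@H]1O[Si](CC)(CC)CC | intermediate
14 | lithium enolate of 13 (not isolated) | [Li]OC1=C(O[Si](CC)(CC)CC)[C@@H](C2(c3ccc(O[Si](C)(C)C(C)(C)C)c(OC)c3)SCCCS2)[C@H](O[C@@H]4C[C@H](C)CC[C@H]4C(C)C)O1 | intermediate
15 | (3R,4R,5R)-3-{[4-(tert-butyldimethylsilyloxy)-3-methoxyphenyl](hydroxy)methyl}-4-{2-[4-(tert-butyldimethylsilyloxy)-3-methoxyphenyl]-1,3-dithian-2-yl}-5-[(1R,2S,5R)-menthyloxy]-3-(triethylsilyloxy)dihydrofuran-2(3H)-one (C7 carbinol epimers) | O=C1O[C@@H](O[C@@H]2C[C@H](C)CC[C@H]2C(C)C)[C@H](C4(c3ccc(O[Si](C)(C)C(C)(C)C)c(OC)c3)SCCCS4)[C@@]1(O[Si](CC)(CC)CC)C(O)c5ccc(O[Si](C)(C)C(C)(C)C)c(OC)c5 | intermediate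
16 | (3R,4R,5R)-4-[4-(tert-butyldimethylsilyloxy)-3-methoxybenzoyl]-3-{[4-(tert-butyldimethylsilyloxy)-3-methoxyphenyl](hydroxy)methyl}-5-[(1R,2S,5R)-menthyloxy]-3-(triethylsilyloxy)dihydrofuran-2(3H)-one (C7 epimers) | O=C1O[C@@H](O[C@@H]2C[C@H](C)CC[C@H]2C(C)C)[C@H](C(=O)c3ccc(O[Si](C)(C)C(C)(C)C)c(OC)c3)[C@@]1(O[Si](CC)(CC)CC)C(O)c5ccc(O[Si](C)(C)C(C)(C)C)c(OC)c5 | intermediate
17 | (2S,3R)-1,4-bis[4-(tert-butyldimethylsilyloxy)-3-methoxyphenyl]-2,3-bis(hydroxymethyl)-2-(triethylsilyloxy)butane-1,4-diol (C7 and C7' epimers) | OC[C@H](C(O)c1ccc(O[Si](C)(C)C(C)(C)C)c(OC)c1)[C@@](CO)(O[Si](CC)(CC)CC)C(O)c2ccc(O[Si](C)(C)C(C)(C)C)c(OC)c2 | intermediate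
18 | (2S,3R,4S)-2-[4-(tert-butyldimethylsilyloxy)-3-methoxyphenyl]-4-{[4-(tert-butyldimethylsilyloxy)-3-methoxyphenyl](hydroxy)methyl}-3-(hydroxymethyl)-4-(triethylsilyloxy)tetrahydrofuran (C7 epimers, not isolated) | OC[C@@H]1[C@@H](c2ccc(O[Si](C)(C)C(C)(C)C)c(OC)c2)OC[C@]1(O[Si](CC)(CC)CC)C(O)c3ccc(O[Si](C)(C)C(C)(C)C)c(OC)c3 | intermediate
19 | (7R,8S,7'S,8'R)-8-O-triethylsilyl-8-hydroxypinoresinol bis(tert-butyldimethylsilyl) ether | COc1cc([C@H]2OC[C@]3(O[Si](CC)(CC)CC)[C@@H](c4ccc(O[Si](C)(C)C(C)(C)C)c(OC)c4)OC[C@H]23)ccc1O[Si](C)(C)C(C)(C)C | intermediate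
20 | 8-hydroxypinoresinol, (3R,3aS,6S,6aR)-3,6-bis(4-hydroxy-3-methoxyphenyl)tetrahydro-1H,3H-furo[3,4-c]furan-3a-ol | COc1cc([C@H]2OC[C@]3(O)[C@@H](c4ccc(O)c(OC)c4)OC[C@H]23)ccc1O | target

## Step count and weak points

Total: 11 steps. Longest linear sequence: 9 steps (steps 1, 2, 5, 6, 7, 8, 9, 10, 11 from furfural 1; the branch from vanillin 6 through steps 3 and 4 is equally long).

**Step 5 (key step).** The most likely failure is capture of the lithium enolate by the sulfonylimine released from the oxaziridine, with oxidation at dithiane sulfur by excess reagent as a second leak. Both stem from the enolate meeting oxidant and by-product in one flask with lithium as counter-ion. Fallback, from 9 and 5 to 12: the two bond formations are uncoupled. The conjugate addition of 10 to 5 is quenched with NH4Cl to give (4R,5R)-4-{2-[4-(tert-butyldimethylsilyloxy)-3-methoxyphenyl]-1,3-dithian-2-yl}-5-[(1R,2S,5R)-menthyloxy]dihydrofuran-2(3H)-one F1. Its potassium enolate, made with KN(SiMe3)2 at −78 °C, is then hydroxylated with (camphorsulfonyl)oxaziridine, whose ketimine by-product does not add enolates, and the route is rejoined at 12.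

**Step 7.** The C8 hydrogen of 13 lies on the same face as the dithianyl group, so enolisation may be slow, and the enolate can fragment by loss of the ring alkoxide if warmed. The congested quaternary lithium aldolate may also revert. Leakage to the other enolate face would give a diastereomer that cannot form the bicycle. Fallback, from 13 to 15: deprotonation with LiN(iPr)2 in the presence of Me3SiCl (internal quench) gives the silyl ketene acetal (4R,5R)-4-{2-[4-(tert-butyldimethylsilyloxy)-3-methoxyphenyl]-1,3-dithian-2-yl}-5-[(1R,2S,5R)-menthyloxy]-3-(triethylsilyloxy)-2-(trimethylsilyloxy)-4,5-dihydrofuran F2. A Mukaiyama aldol addition of F2 to 7 (BF3·OEt2, CH2Cl2, −78 °C) is irreversible, goes through an open transition state with the same facial bias, and returns to 15.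

**Step 8.** Once the ketone is free, C8'–H is α to it and β to the acetal oxygens, so epimerisation at C8', β-elimination of the acetal and retro-aldol loss of C7 become possible. A sluggish hydrolysis of the hindered thioketal would lengthen the exposure. Fallback, from 15 to 17: the order is reversed. LiAlH4 reduction of 15 with the dithiane in place gives the triol (2S,3S)-1-[4-(tert-butyldimethylsilyloxy)-3-methoxyphenyl]-3-{2-[4-(tert-butyldimethylsilyloxy)-3-methoxyphenyl]-1,3-dithian-2-yl}-2-(hydroxymethyl)-2-(triethylsilyloxy)butane-1,4-diol F3. Hydrolysis with Hg(ClO4)2/CaCO3 then gives the hydroxy ketone (2S,3S)-1,4-bis[4-(tert-butyldimethylsilyloxy)-3-methoxyphenyl]-4-hydroxy-2,3-bis(hydroxymethyl)-3-(triethylsilyloxy)butan-1-one F4, which is sheltered as its five-membered hemiketal with the C9 hydroxyl and is reduced at once with NaBH4 (MeOH, 0 °C) to 17.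

**Step 10.** Three things can go wrong at the cation stage:
- a pinacol-type 1,2-shift from C8 to the C7 cation;
- irreversible Friedel–Crafts closure of a benzylic cation onto the other arene, giving an aryltetralin;
- incomplete exo selectivity at C7 or C7', since the preference between exo and endo furofurans is not large.

Acid may also loosen the triethylsilyl ether. Fallback, from 17 to 20: the silyl groups are removed first (Bu4NF, AcOH) to give (2S,3R)-1,4-bis(4-hydroxy-3-methoxyphenyl)-2,3-bis(hydroxymethyl)butane-1,2,4-triol F5. Its free p-hydroxybenzyl alcohols are closed through p-quinone methides under mild protic conditions (dilute aqueous HCl in dioxane, rt). This is the mode of ring closure by which the hydroxymethyl groups trap the quinone methides in pinoresinol formation; it avoids long-lived silyloxybenzyl cations and gives 20 directly.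

## Further compounds

F1 | step 5 | (4R,5R)-4-{2-[4-(tert-butyldimethylsilyloxy)-3-methoxyphenyl]-1,3-dithian-2-yl}-5-[(1R,2S,5R)-menthyloxy]dihydrofuran-2(3H)-one | O=C1C[C@@H](C2(c3ccc(O[Si](C)(C)C(C)(C)C)c(OC)c3)SCCCS2)[C@H](O[C@@H]4C[C@H](C)CC[C@H]4C(C)C)O1
F2 | step 7 | (4R,5R)-4-{2-[4-(tert-butyldimethylsilyloxy)-3-methoxyphenyl]-1,3-dithian-2-yl}-5-[(1R,2S,5R)-menthyloxy]-3-(triethylsilyloxy)-2-(trimethylsilyloxy)-4,5-dihydrofuran | C[Si](C)(C)OC1=C(O[Si](CC)(CC)CC)[C@@H](C2(c3ccc(O[Si](C)(C)C(C)(C)C)c(OC)c3)SCCCS2)[C@H](O[C@@H]4C[C@H](C)CC[C@H]4C(C)C)O1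
F3 | step 8 | (2S,3S)-1-[4-(tert-butyldimethylsilyloxy)-3-methoxyphenyl]-3-{2-[4-(tert-butyldimethylsilyloxy)-3-methoxyphenyl]-1,3-dithian-2-yl}-2-(hydroxymethyl)-2-(triethylsilyloxy)butane-1,4-diol (C7 epimers) | OC[C@H](C1(c2ccc(O[Si](C)(C)C(C)(C)C)c(OC)c2)SCCCS1)[C@@](CO)(O[Si](CC)(CC)CC)C(O)c3ccc(O[Si](C)(C)C(C)(C)C)c(OC)c3
F4 | step 8 | (2S,3S)-1,4-bis[4-(tert-butyldimethylsilyloxy)-3-methoxyphenyl]-4-hydroxy-2,3-bis(hydroxymethyl)-3-(triethylsilyloxy)butan-1-one (C7 epimers, open form of the hemiketal) | OC[C@H](C(=O)c1ccc(O[Si](C)(C)C(C)(C)C)c(OC)c1)[C@@](CO)(O[Si](CC)(CC)CC)C(O)c2ccc(O[Si](C)(C)C(C)(C)C)c(OC)c2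
F5 | step 10 | (2S,3R)-1,4-bis(4-hydroxy-3-methoxyphenyl)-2,3-bis(hydroxymethyl)butane-1,2,4-triol (C7 and C7' epimers) | OC[C@H](C(O)c1ccc(O)c(OC)c1)[C@@](CO)(O)C(O)c2ccc(O)c(OC)c2
A1 | alternative 1 | 8-O-triethylsilyl-8-hydroxypinoresinol bis(tert-butyldimethylsilyl) ether (identical with 19) | COc1cc([C@H]2OC[C@]3(O[Si](CC)(CC)CC)[C@@H](c4ccc(O[Si](C)(C)C(C)(C)C)c(OC)c4)OC[C@H]23)ccc1O[Si](C)(C)C(C)(C)C
A2 | alternative 1 | 2,6-diacetoxy-1-(triethylsilyloxy)-3,7-dioxabicyclo[3.3.0]octane with the C8 and C8' configuration of 20 (anomer mixture) | CC(=O)OC1OC[C@]2(O[Si](CC)(CC)CC)C(OC(C)=O)OC[C@H]12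
A3 | alternative 1 | [4-(tert-butyldimethylsilyloxy)-3-methoxyphenyl]zinc bromide | COc1cc([Zn]Br)ccc1O[Si](C)(C)C(C)(C)C
A4 | alternative 1 | (S)-malic acid | OC(=O)C[C@H](O)C(=O)O
A5 | alternative 2 | 3-[4-(tert-butyldimethylsilyloxy)-3-methoxybenzyl]-4-[(tert-butyldiphenylsilyloxy)methyl]-5-(3-methoxy-4-pivaloyloxyphenyl)tetrahydrofuran-3-carbaldehyde with the C7', C8' and C8 configuration of ring A of 20 | COc1cc([C@H]2OC[C@](C=O)(Cc3ccc(O[Si](C)(C)C(C)(C)C)c(OC)c3)[C@@H]2CO[Si](c3ccccc3)(c3ccccc3)C(C)(C)C)ccc1OC(=O)C(C)(C)C
A6 | alternative 2 | 4-formyl-2-methoxyphenyl pivalate | COc1cc(C=O)ccc1OC(=O)C(C)(C)C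
A7 | alternative 2 | (2R,3E)-3-[4-(tert-butyldimethylsilyloxy)-3-methoxybenzyl]-5-(tert-butyldiphenylsilyloxy)pent-3-ene-1,2-diol | OC[C@H](O)/C(Cc1ccc(O[Si](C)(C)C(C)(C)C)c(OC)c1)=C/CO[Si](c1ccccc1)(c1ccccc1)C(C)(C)C
A8 | alternative 3 | 4,7-bis[4-(tert-butyldimethylsilyloxy)-3-methoxyphenyl]-1-(tert-butyldimethylsilyloxy)-3-oxabicyclo[3.2.0]heptan-6-one (both aryl groups exo) | COc1cc([C@H]2OC[C@]3(O[Si](C)(C)C(C)(C)C)[C@@H](c4ccc(O[Si](C)(C)C(C)(C)C)c(OC)c4)C(=O)[C@H]23)ccc1O[Si](C)(C)C(C)(C)C
A9 | alternative 3 | (2S)-4-(tert-butyldimethylsilyloxy)-2-[4-(tert-butyldimethylsilyloxy)-3-methoxyphenyl]-2,5-dihydrofuran | COc1cc([C@H]2OCC(O[Si](C)(C)C(C)(C)C)=C2)ccc1O[Si](C)(C)C(C)(C)C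
A10 | alternative 3 | 2-[4-(tert-butyldimethylsilyloxy)-3-methoxyphenyl]acetyl chloride | COc1cc(CC(=O)Cl)ccc1O[Si](C)(C)C(C)(C)C
A11 | alternative 3 | [4-(tert-butyldimethylsilyloxy)-3-methoxyphenyl]ketene | COc1cc(C=C=O)ccc1O[Si](C)(C)C(C)(C)C
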